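The route disconnects C9–C10 of the cycloheptane ring (longipinane numbering: C1 ketone, C2=C3, cyclobutane C4–C5–C11–C10, C6 gem-dimethyl, C7–C9 oxygenated). The feature exploited is the quaternary cyclobutane carbon C10: its methyl group and its bond to C9 both derive from one exocyclic methylene. In one operation, hydrogen-atom transfer from an iron hydride converts this methylene into the methyl-bearing tertiary radical, which closes the seven-membered ring 7-endo onto a β-sulfonyl enone on the C5 side chain and restores C8=C9 by loss of the sulfonyl radical. The precursor is a 6-methylidenebicyclo[3.1.1]hept-3-en-2-one bearing a CMe2–CO–CH=CH–SO2Ph chain, assembled by an intramolecular vinylketene–alkene cycloaddition.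

Key step: step 16

Remark on the chemistry: tricyclic compounds carry longipinane locants (TBS = tert-butyldimethylsilyl, TES = triethylsilyl); in step 6 the catalyst antipode is the one that directs the dienolate to the Re face of the enal (5R), the configuration required if the C1 silyloxy group sits syn to the cyclobutanone bridge in step 9, as argued there.

Step 1
Reactants: 1 2,2-dimethylpropane-1,3-diol
Product: 2 3-[(tert-butyldimethylsilyl)oxy]-2,2-dimethylpropan-1-ol
Conditions: NaH (1 equiv), THF, 0 °C; TBSCl (1 equiv), 0 °C to rt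
Reagents that add atoms: tert-butyldimethylsilyl chloride, CC(C)(C)[Si](C)(C)Cl
Why: Williamson-type O-silylation of the sparingly soluble monosodium alkoxide of a symmetrical diol, which should react once and leave the second hydroxyl free.

Step 2
Reactants: 2 3-[(tert-butyldimethylsilyl)oxy]-2,2-dimethylpropan-1-ol
Product: 3 3-[(tert-butyldimethylsilyl)oxy]-2,2-dimethylpropanal
Conditions: TEMPO (cat.), PhI(OAc)2, CH2Cl2, rt
Reagents that add atoms: none
Why: TEMPO-catalysed oxidation of a primary alcohol should stop at the non-enolisable neopentyl aldehyde and leave the silyl ether intact.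

Step 3
Reactants: 3 3-[(tert-butyldimethylsilyl)oxy]-2,2-dimethylpropanal; 4 diethyl {2-[methoxy(methyl)amino]-2-oxoethyl}phosphonate
Product: 5 (2E)-5-[(tert-butyldimethylsilyl)oxy]-N-methoxy-N,4,4-trimethylpent-2-enamide
Conditions: NaH, THF, 0 °C to rt
Reagents that add atoms: none
Why: Horner–Wadsworth–Emmons olefination with a stabilised phosphonate anion should give the E-configured unsaturated Weinreb amide, since the α-quaternary aldehyde cannot enolise.

Step 4
Reactants: 5 (2E)-5-[(tert-butyldimethylsilyl)oxy]-N-methoxy-N,4,4-trimethylpent-2-enamide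
Product: 6 (2E)-5-[(tert-butyldimethylsilyl)oxy]-4,4-dimethylpent-2-enal
Conditions: i-Bu2AlH, THF, −78 °C; aq. potassium sodium tartrate
Reagents that add atoms: none
Why: Weinreb amide reduction, in which the chelated aluminium hemiaminal survives until work-up, should release the enal without over-reduction or 1,4-reduction.

Step 5
Reactants: 7 methyl 3-methylbut-2-enoate
Product: 8 tert-butyl[(1-methoxy-3-methylbuta-1,3-dien-1-yl)oxy]dimethylsilane
Conditions: LiN(i-Pr)2, THF, −78 °C; TBSCl, DMPU, −78 °C to rt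
Reagents that add atoms: tert-butyldimethylsilyl chloride, CC(C)(C)[Si](C)(C)Cl
Why: Kinetic γ-deprotonation of the ester and O-silylation of the extended enolate (silyl ketene acetal formation) should give the silyl dienolate.

Step 6
Reactants: 6 (2E)-5-[(tert-butyldimethylsilyl)oxy]-4,4-dimethylpent-2-enal; 8 tert-butyl[(1-methoxy-3-methylbuta-1,3-dien-1-yl)oxy]dimethylsilane
Product: 9 methyl (2E,5R,6E)-9-[(tert-butyldimethylsilyl)oxy]-5-hydroxy-3,8,8-trimethylnona-2,6-dienoate
Conditions: SiCl4, chiral bisphosphoramide Lewis base derived from N,N′-dimethyl-1,1′-binaphthyl-2,2′-diamine (5 mol%), CH2Cl2, −78 °C; aqueous work-up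
Reagents that add atoms: none
Why: Catalytic enantioselective vinylogous Mukaiyama aldol addition, in which the Lewis-base-activated chlorosilyl cation binds the enal and the γ-carbon of the dienolate attacks the carbonyl through an open transition state, should give the 2E enoate and, by Re-face attack, the 5R carbinol that later fixes the absolute configuration of the bicyclic core.

Step 7
Reactants: 9 methyl (2E,5R,6E)-9-[(tert-butyldimethylsilyl)oxy]-5-hydroxy-3,8,8-trimethylnona-2,6-dienoate
Product: 10 methyl (2E,5R,6E)-5,9-bis[(tert-butyldimethylsilyl)oxy]-3,8,8-trimethylnona-2,6-dienoate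
Conditions: TBSCl, imidazole, DMF, rt
Reagents that add atoms: tert-butyldimethylsilyl chloride, CC(C)(C)[Si](C)(C)Cl
Why: Silyl ether protection of the secondary allylic alcohol is needed so that the acid chloride of step 9 can be formed.

Step 8
Reactants: 10 methyl (2E,5R,6E)-5,9-bis[(tert-butyldimethylsilyl)oxy]-3,8,8-trimethylnona-2,6-dienoate
Product: 11 (2E,5R,6E)-5,9-bis[(tert-butyldimethylsilyl)oxy]-3,8,8-trimethylnona-2,6-dienoic acid
Conditions: LiOH, THF/MeOH/H2O, 45 °C; then aq. HCl to pH 4
Reagents that add atoms: lithium hydroxide, [Li+].[OH-]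
Why: Saponification of the conjugated methyl ester should leave both silyl ethers in place, and the δ-silyloxy group is not eliminated because the carboxylate does not form a dienolate.

Step 9
Reactants: 11 (2E,5R,6E)-5,9-bis[(tert-butyldimethylsilyl)oxy]-3,8,8-trimethylnona-2,6-dienoic acid
Product: 14 (1S,2R,5R,7S)-2-[(tert-butyldimethylsilyl)oxy]-7-{1-[(tert-butyldimethylsilyl)oxy]-2-methylpropan-2-yl}-4-methylidenebicyclo[3.1.1]heptan-6-one, via acid chloride 12 (not isolated), via vinylketene 13 (not isolated)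
Conditions: 1-chloro-N,N,2-trimethylprop-1-en-1-amine, CH2Cl2, 0 °C to rt; then slow addition to Et3N, toluene, 110 °C, 0.01 M; chromatography
Reagents that add atoms: none
Why: Intramolecular [2+2] cycloaddition of a vinylketene (from γ-dehydrochlorination of the enoyl chloride) to the E-alkene, the reaction type that turns geranic-type acid chlorides into 2-methylidenebicyclo[3.1.1]heptan-6-ones; the ketene carbon should bond to the less hindered alkene carbon next to the silyloxy carbon (bridged mode, since the allylic oxygen disfavours positive charge there), suprafacial addition to the E-alkene places the side chain anti to the three-carbon bridge, and the silyloxy group should sit syn to the carbonyl bridge (C–H rather than C–O anti to the forming bond), so that the R carbinol sets the 1S,5R,7S core, the minor diastereomer being removed by chromatography.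

Step 10
Reactants: 14 (1S,2R,5R,7S)-2-[(tert-butyldimethylsilyl)oxy]-7-{1-[(tert-butyldimethylsilyl)oxy]-2-methylpropan-2-yl}-4-methylidenebicyclo[3.1.1]heptan-6-one
Product: 15 (1R,2R,5R,7S)-2-[(tert-butyldimethylsilyl)oxy]-7-{1-[(tert-butyldimethylsilyl)oxy]-2-methylpropan-2-yl}-4,6-dimethylidenebicyclo[3.1.1]heptane
Conditions: Ph3PCH3Br, KOtBu, THF, 0 °C to rt
Reagents that add atoms: methyltriphenylphosphonium bromide, C[P+](c1ccccc1)(c1ccccc1)c1ccccc1.[Br-]
Why: Wittig methylenation of the strained cyclobutanone, which cannot enolise because both α-carbons are bridgeheads, installs the methylene that becomes C10 and its methyl group.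

Step 11
Reactants: 15 (1R,2R,5R,7S)-2-[(tert-butyldimethylsilyl)oxy]-7-{1-[(tert-butyldimethylsilyl)oxy]-2-methylpropan-2-yl}-4,6-dimethylidenebicyclo[3.1.1]heptane
Product: 16 (1R,2R,5R,7S)-7-(1-hydroxy-2-methylpropan-2-yl)-4,6-dimethylidenebicyclo[3.1.1]heptan-2-ol
Conditions: Bu4NF, THF, rt
Reagents that add atoms: none
Why: Fluoride-mediated cleavage of both silyl ethers under non-acidic conditions avoids protonation of the methylenecyclobutane.

Step 12
Reactants: 16 (1R,2R,5R,7S)-7-(1-hydroxy-2-methylpropan-2-yl)-4,6-dimethylidenebicyclo[3.1.1]heptan-2-ol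
Product: 18 2-methyl-2-[(1R,5R,7S)-4-methyl-6-methylidene-2-oxobicyclo[3.1.1]hept-3-en-7-yl]propanal, via deconjugated keto aldehyde 17 (not isolated)
Conditions: Dess–Martin periodinane, CH2Cl2, rt; aqueous work-up; then DBU (cat.), CH2Cl2, rt
Reagents that add atoms: none
Why: Dess–Martin oxidation of both alcohols followed by base-mediated migration of the exocyclic alkene into conjugation with the new ketone (a verbenone-type enone is the thermodynamic isomer); the aldehyde cannot enolise and the cyclobutane methylene cannot move because its neighbours are bridgeheads.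

Step 13
Reactants: 18 2-methyl-2-[(1R,5R,7S)-4-methyl-6-methylidene-2-oxobicyclo[3.1.1]hept-3-en-7-yl]propanal
Product: 19 (1R,5R,7S)-7-(3-hydroxy-2-methylpent-4-yn-2-yl)-4-methyl-6-methylidenebicyclo[3.1.1]hept-3-en-2-one (carbinol epimers)
Conditions: HC≡CMgBr, THF, −78 to −30 °C; aq. NH4Cl
Reagents that add atoms: ethynylmagnesium bromide, C#C[Mg]Br
Why: Grignard addition of the acetylide should be chemoselective for the aldehyde over the hindered β,β-disubstituted enone at low temperature, and the new carbinol centre is erased in step 14.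

Step 14
Reactants: 19 (1R,5R,7S)-7-(3-hydroxy-2-methylpent-4-yn-2-yl)-4-methyl-6-methylidenebicyclo[3.1.1]hept-3-en-2-one
Product: 20 (1R,5R,7S)-4-methyl-6-methylidene-7-(2-methyl-3-oxopent-4-yn-2-yl)bicyclo[3.1.1]hept-3-en-2-one
Conditions: Dess–Martin periodinane, CH2Cl2, 0 °C to rt
Reagents that add atoms: none
Why: Dess–Martin oxidation converts the propargylic alcohol into the ynone under neutral conditions.

Step 15
Reactants: 20 (1R,5R,7S)-4-methyl-6-methylidene-7-(2-methyl-3-oxopent-4-yn-2-yl)bicyclo[3.1.1]hept-3-en-2-one; 21 sodium benzenesulfinate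
Product: 22 (1R,5R,7S)-4-methyl-6-methylidene-7-[(4E)-2-methyl-3-oxo-5-(phenylsulfonyl)pent-4-en-2-yl]bicyclo[3.1.1]hept-3-en-2-one
Conditions: AcOH, THF/H2O, rt
Reagents that add atoms: none
Why: Conjugate (sulfa-Michael) addition of sulfinate to the terminal ynone under buffered acidic conditions should give the thermodynamically preferred E-β-sulfonyl enone, while the β,β-disubstituted ring enone does not compete.

Step 16
Reactants: 22 (1R,5R,7S)-4-methyl-6-methylidene-7-[(4E)-2-methyl-3-oxo-5-(phenylsulfonyl)pent-4-en-2-yl]bicyclo[3.1.1]hept-3-en-2-one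
Product: 23 (4R,5S,10R,11R)-longipina-2,8-diene-1,7-dione
Conditions: Fe(acac)3 (0.3 equiv), PhSiH3 (2.5 equiv), i-PrOH/THF (1:4), 0.01 M, 40 °C, argon
Reagents that add atoms: none
Why: The iron hydride formed from Fe(acac)3, PhSiH3 and the alcohol transfers a hydrogen atom to the terminal CH2 of the C10 methylene, which creates the C10 methyl group and the tertiary cyclobutyl radical; this radical adds to C9 of the β-sulfonyl enone, and the resulting α-keto radical at C8 expels PhSO2•, which divalent iron reduces to sulfinate while trivalent iron is regenerated. The closest known reaction type is the metal-hydride hydrogen-atom-transfer Giese addition of 1,1-disubstituted alkenes to electron-poor alkenes, here ended by the β-sulfonyl radical elimination known for vinyl sulfone acceptors. The cycloheptenone closes in the 7-endo-trig mode; attack at C8 (6-exo) is disfavoured because it would give a less stabilised α-sulfonyl radical and a three-atom bridge across the cyclobutane. The new stereocenter C10 is controlled by the tether: C9 can reach only the lobe of the radical on the cyclobutane face that carries the C5 side chain, so the methyl group ends syn to the enone bridge (10R). The step needs chemoselective hydrogen-atom transfer to the 1,1-disubstituted alkene, secured because C2=C3 and C8=C9 are conjugated to ketone or sulfone and are poor hydrogen-atom acceptors, and it needs cyclisation to outrun reduction of the radical, which the gem-dimethyl group at C6 and high dilution favour. Isopropanol is used in place of a primary alcohol to limit solvent addition to the electrophilic sulfonyl enone.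

Step 17
Reactants: 23 (4R,5S,10R,11R)-longipina-2,8-diene-1,7-dione
Product: 24 C1 trimethylsilyl dienol ether of 23 (C1(OSiMe3)=C2, exocyclic C3=CH2, C7 ketone and C8=C9 unchanged)
Conditions: KN(SiMe3)2, THF, −78 to −40 °C; Me3SiCl; non-aqueous work-up, used crude
Reagents that add atoms: trimethylsilyl chloride, C[Si](C)(C)Cl
Why: γ-Deprotonation and O-silylation (silyl dienol ether formation) can occur only at the C1 enone, because the C7 ketone has a quaternary and a vinylic α-carbon and C11 is a bridgehead, so C1 is masked for the reduction that follows.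

Step 18
Reactants: 24 C1 trimethylsilyl dienol ether of 23
Product: 26 (4R,5S,7R,10R,11R)-7-hydroxylongipina-2,8-dien-1-one, via dienol ether alcohol 25 (not isolated)
Conditions: (S)-2-methyl-CBS-oxazaborolidine (0.2 equiv), catecholborane, toluene, −78 to −40 °C; MeOH; then K2CO3 (cat.), MeOH, 0 °C
Reagents that add atoms: none
Why: Corey–Bakshi–Shibata reduction is used because the two faces of the C7 ketone differ only through the remote C1 and C3 substituents, so the catalyst has to choose the face; with quaternary C6 as the large and vinylic C8 as the small group the S catalyst should deliver hydride syn to C11 (7R), the basic methanol work-up then cleaves the dienol ether back to the conjugated C1 enone, and any residual enantiomer of the core becomes a separable diastereomer.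

Step 19
Reactants: 26 (4R,5S,7R,10R,11R)-7-hydroxylongipina-2,8-dien-1-one
Product: 27 (4R,5S,7R,10R,11R)-7-[(triethylsilyl)oxy]longipina-2,8-dien-1-one
Conditions: Et3SiOTf, 2,6-lutidine, CH2Cl2, −78 °C
Reagents that add atoms: triethylsilyl trifluoromethanesulfonate, CC[Si](CC)(CC)OS(=O)(=O)C(F)(F)F
Why: Silyl ether formation with a silyl triflate protects the hindered C7 alcohol, so that C7 stays free of acyl groups and its bulk directs the dihydroxylation.

Step 20
Reactants: 27 (4R,5S,7R,10R,11R)-7-[(triethylsilyl)oxy]longipina-2,8-dien-1-one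
Product: 28 (4R,5S,7S,8S,9S,10R,11R)-8,9-dihydroxy-7-[(triethylsilyl)oxy]longipin-2-en-1-one
Conditions: OsO4 (5 mol%), NMO, acetone/H2O, rt
Reagents that add atoms: 4-methylmorpholine N-oxide, C[N+]1([O-])CCOCC1; water, O
Why: OsO4-catalysed syn-dihydroxylation should take place only at C8=C9 (C2=C3 is deactivated by the ketone) and on the face anti to the allylic C7 silyloxy group, which sets the 8,9-cis diol trans to the C7 oxygen.

Step 21
Reactants: 28 (4R,5S,7S,8S,9S,10R,11R)-8,9-dihydroxy-7-[(triethylsilyl)oxy]longipin-2-en-1-one; 29 (2Z)-2-methylbut-2-enoic acid (angelic acid)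
Product: 31 (4R,5S,7S,8S,9S,10R,11R)-9-hydroxy-1-oxo-7-[(triethylsilyl)oxy]longipin-2-en-8-yl (2Z)-2-methylbut-2-enoate, via mixed anhydride 30 (not isolated)
Conditions: 29, 2,4,6-trichlorobenzoyl chloride, Et3N, toluene, rt; then 28, toluene, 80 °C
Reagents that add atoms: none
Why: Yamaguchi-type esterification through the mixed anhydride without a nucleophilic catalyst should keep the Z geometry of the angelate, and the C8 hydroxyl, flanked by two CH carbons, should react before the C9 hydroxyl next to quaternary C10.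

Step 22
Reactants: 31 (4R,5S,7S,8S,9S,10R,11R)-9-hydroxy-1-oxo-7-[(triethylsilyl)oxy]longipin-2-en-8-yl (2Z)-2-methylbut-2-enoate
Product: 32 (4R,5S,7S,8S,9S,10R,11R)-9-[(3-methylbutanoyl)oxy]-1-oxo-7-[(triethylsilyl)oxy]longipin-2-en-8-yl (2Z)-2-methylbut-2-enoate
Conditions: (i-PrCH2CO)2O, DMAP, Et3N, CH2Cl2, rt
Reagents that add atoms: 3-methylbutanoic anhydride, CC(C)CC(=O)OC(=O)CC(C)C
Why: DMAP-catalysed acyl transfer from an aliphatic anhydride (Steglich-type acylation) should esterify the remaining hindered C9 hydroxyl under conditions in which an existing angelate ester keeps its geometry.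

Step 23
Reactants: 32 (4R,5S,7S,8S,9S,10R,11R)-9-[(3-methylbutanoyl)oxy]-1-oxo-7-[(triethylsilyl)oxy]longipin-2-en-8-yl (2Z)-2-methylbut-2-enoate
Product: 33 (4R,5S,7S,8R,9S,10R,11R)-7-hydroxy-9-[(3-methylbutanoyl)oxy]-1-oxolongipin-2-en-8-yl (2Z)-2-methylbut-2-enoate (CNP0151972.1)
Conditions: HF·pyridine, THF/pyridine, 0 °C to rt
Reagents that add atoms: none
Why: Fluoride-mediated cleavage of the triethylsilyl ether under buffered conditions should leave both esters, the enone and the Z-alkene untouched and should not promote acyl migration.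

Compound list
1 | 2,2-dimethylpropane-1,3-diol | OCC(C)(C)CO | starting material
2 | 3-[(tert-butyldimethylsilyl)oxy]-2,2-dimethylpropan-1-ol | CC(C)(C)[Si](C)(C)OCC(C)(C)CO | intermediate
3 | 3-[(tert-butyldimethylsilyl)oxy]-2,2-dimethylpropanal | CC(C)(C)[Si](C)(C)OCC(C)(C)C=O | intermediate
4 | diethyl {2-[methoxy(methyl)amino]-2-oxoethyl}phosphonate | CCOP(=O)(OCC)CC(=O)N(C)OC | starting material
5 | (2E)-5-[(tert-butyldimethylsilyl)oxy]-N-methoxy-N,4,4-trimethylpent-2-enamide | CON(C)C(=O)/C=C/C(C)(C)CO[Si](C)(C)C(C)(C)C | intermediate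
6 | (2E)-5-[(tert-butyldimethylsilyl)oxy]-4,4-dimethylpent-2-enal | O=C/C=C/C(C)(C)CO[Si](C)(C)C(C)(C)C | intermediate
7 | methyl 3-methylbut-2-enoate | COC(=O)C=C(C)C | starting material
8 | tert-butyl[(1-methoxy-3-methylbuta-1,3-dien-1-yl)oxy]dimethylsilane (ketene acetal geometry not controlled) | COC(=CC(C)=C)O[Si](C)(C)C(C)(C)C | intermediate
9 | methyl (2E,5R,6E)-9-[(tert-butyldimethylsilyl)oxy]-5-hydroxy-3,8,8-trimethylnona-2,6-dienoate | COC(=O)/C=C(\C)C[C@@H](O)/C=C/C(C)(C)CO[Si](C)(C)C(C)(C)C | intermediate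
10 | methyl (2E,5R,6E)-5,9-bis[(tert-butyldimethylsilyl)oxy]-3,8,8-trimethylnona-2,6-dienoate | COC(=O)/C=C(\C)C[C@@H](O[Si](C)(C)C(C)(C)C)/C=C/C(C)(C)CO[Si](C)(C)C(C)(C)C | intermediate
11 | (2E,5R,6E)-5,9-bis[(tert-butyldimethylsilyl)oxy]-3,8,8-trimethylnona-2,6-dienoic acid | OC(=O)/C=C(\C)C[C@@H](O[Si](C)(C)C(C)(C)C)/C=C/C(C)(C)CO[Si](C)(C)C(C)(C)C | intermediate
12 | (2E,5R,6E)-5,9-bis[(tert-butyldimethylsilyl)oxy]-3,8,8-trimethylnona-2,6-dienoyl chloride | ClC(=O)/C=C(\C)C[C@@H](O[Si](C)(C)C(C)(C)C)/C=C/C(C)(C)CO[Si](C)(C)C(C)(C)C | intermediate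
13 | (5R,6E)-5,9-bis[(tert-butyldimethylsilyl)oxy]-8,8-dimethyl-3-methylidenenona-1,6-dien-1-one (vinylketene) | O=C=CC(=C)C[C@@H](O[Si](C)(C)C(C)(C)C)/C=C/C(C)(C)CO[Si](C)(C)C(C)(C)C | intermediate
14 | (1S,2R,5R,7S)-2-[(tert-butyldimethylsilyl)oxy]-7-{1-[(tert-butyldimethylsilyl)oxy]-2-methylpropan-2-yl}-4-methylidenebicyclo[3.1.1]heptan-6-one (side chain anti to the C2–C4 bridge, silyloxy syn to the carbonyl bridge) | CC(C)(C)[Si](C)(C)OCC(C)(C)[C@@H]2[C@H]3[C@H](O[Si](C)(C)C(C)(C)C)CC(=C)[C@@H]2C3=O | intermediate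
15 | (1R,2R,5R,7S)-2-[(tert-butyldimethylsilyl)oxy]-7-{1-[(tert-butyldimethylsilyl)oxy]-2-methylpropan-2-yl}-4,6-dimethylidenebicyclo[3.1.1]heptane | CC(C)(C)[Si](C)(C)OCC(C)(C)[C@@H]2[C@H]3[C@H](O[Si](C)(C)C(C)(C)C)CC(=C)[C@@H]2C3=C | intermediate
16 | (1R,2R,5R,7S)-7-(1-hydroxy-2-methylpropan-2-yl)-4,6-dimethylidenebicyclo[3.1.1]heptan-2-ol | OCC(C)(C)[C@@H]2[C@H]3[C@H](O)CC(=C)[C@@H]2C3=C | intermediate
17 | 2-methyl-2-[(1R,5R,7S)-4,6-dimethylidene-2-oxobicyclo[3.1.1]heptan-7-yl]propanal | O=CC(C)(C)[C@@H]2[C@H]3C(=O)CC(=C)[C@@H]2C3=C | intermediate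
18 | 2-methyl-2-[(1R,5R,7S)-4-methyl-6-methylidene-2-oxobicyclo[3.1.1]hept-3-en-7-yl]propanal | O=CC(C)(C)[C@@H]2[C@H]3C(=O)C=C(C)[C@@H]2C3=C | intermediate
19 | (1R,5R,7S)-7-(3-hydroxy-2-methylpent-4-yn-2-yl)-4-methyl-6-methylidenebicyclo[3.1.1]hept-3-en-2-one (carbinol epimers) | C#CC(O)C(C)(C)[C@@H]2[C@H]3C(=O)C=C(C)[C@@H]2C3=C | intermediate
20 | (1R,5R,7S)-4-methyl-6-methylidene-7-(2-methyl-3-oxopent-4-yn-2-yl)bicyclo[3.1.1]hept-3-en-2-one | C#CC(=O)C(C)(C)[C@@H]2[C@H]3C(=O)C=C(C)[C@@H]2C3=C | intermediate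
21 | sodium benzenesulfinate | [Na+].[O-]S(=O)c1ccccc1 | starting material
22 | (1R,5R,7S)-4-methyl-6-methylidene-7-[(4E)-2-methyl-3-oxo-5-(phenylsulfonyl)pent-4-en-2-yl]bicyclo[3.1.1]hept-3-en-2-one | O=C(/C=C/S(=O)(=O)c1ccccc1)C(C)(C)[C@@H]2[C@H]3C(=O)C=C(C)[C@@H]2C3=C | intermediate
23 | (4R,5S,10R,11R)-longipina-2,8-diene-1,7-dione | O=C1C(C)(C)[C@@H]2[C@H]3C(=O)C=C(C)[C@@H]2[C@@]3(C)C=C1 | intermediate
24 | C1 trimethylsilyl dienol ether of 23 (C1(OSiMe3)=C2, exocyclic C3=CH2, C7 ketone, C8=C9) | O=C1C(C)(C)[C@@H]2[C@H]3C(O[Si](C)(C)C)=CC(=C)[C@@H]2[C@@]3(C)C=C1 | intermediate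
25 | (7R)-7-hydroxy derivative of 24 (C1 trimethylsilyl dienol ether retained) | O[C@H]1C(C)(C)[C@@H]2[C@H]3C(O[Si](C)(C)C)=CC(=C)[C@@H]2[C@@]3(C)C=C1 | intermediate
26 | (4R,5S,7R,10R,11R)-7-hydroxylongipina-2,8-dien-1-one (hydroxyl on the face of C4) | O[C@H]1C(C)(C)[C@@H]2[C@H]3C(=O)C=C(C)[C@@H]2[C@@]3(C)C=C1 | intermediate
27 | (4R,5S,7R,10R,11R)-7-[(triethylsilyl)oxy]longipina-2,8-dien-1-one | CC[Si](CC)(CC)O[C@H]1C(C)(C)[C@@H]2[C@H]3C(=O)C=C(C)[C@@H]2[C@@]3(C)C=C1 | intermediate
28 | (4R,5S,7S,8S,9S,10R,11R)-8,9-dihydroxy-7-[(triethylsilyl)oxy]longipin-2-en-1-one (8,9-cis, both trans to the C7 oxygen) | O[C@@H]1[C@@H](O[Si](CC)(CC)CC)C(C)(C)[C@@H]2[C@H]3C(=O)C=C(C)[C@@H]2[C@@]3(C)[C@@H]1O | intermediate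
29 | (2Z)-2-methylbut-2-enoic acid (angelic acid) | C/C=C(/C)C(=O)O | starting material
30 | (2Z)-2-methylbut-2-enoic 2,4,6-trichlorobenzoic anhydride | C/C=C(/C)C(=O)OC(=O)c1c(Cl)cc(Cl)cc1Cl | intermediate
31 | (4R,5S,7S,8S,9S,10R,11R)-9-hydroxy-1-oxo-7-[(triethylsilyl)oxy]longipin-2-en-8-yl (2Z)-2-methylbut-2-enoate | C/C=C(/C)C(=O)O[C@@H]1[C@@H](O[Si](CC)(CC)CC)C(C)(C)[C@@H]2[C@H]3C(=O)C=C(C)[C@@H]2[C@@]3(C)[C@@H]1O | intermediate
32 | (4R,5S,7S,8S,9S,10R,11R)-9-[(3-methylbutanoyl)oxy]-1-oxo-7-[(triethylsilyl)oxy]longipin-2-en-8-yl (2Z)-2-methylbut-2-enoate | C/C=C(/C)C(=O)O[C@@H]1[C@@H](O[Si](CC)(CC)CC)C(C)(C)[C@@H]2[C@H]3C(=O)C=C(C)[C@@H]2[C@@]3(C)[C@@H]1OC(=O)CC(C)C | intermediate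
33 | (4R,5S,7S,8R,9S,10R,11R)-7-hydroxy-9-[(3-methylbutanoyl)oxy]-1-oxolongipin-2-en-8-yl (2Z)-2-methylbut-2-enoate | C/C=C(/C)C(=O)O[C@@H]1[C@@H](O)C(C)(C)[C@@H]2[C@H]3C(=O)C=C(C)[C@@H]2[C@@]3(C)[C@@H]1OC(=O)CC(C)C | target

Total step count: 23. Longest linear sequence: 22 steps (steps 1–4 and 6–23, from 1 to 33); step 5 is the single side branch.

Steps most likely to fail

Step 9. The 1,2-disubstituted alkene, deactivated by its allylic oxygen, is a weak partner for the ketene, so the vinylketene may oligomerise or close in the fused bicyclo[3.2.0] sense, and facial discrimination by the silyloxy carbon may be incomplete. The fallback replaces the ketene by a more electrophilic keteniminium salt on a saturated tether and introduces the ring alkene afterwards; it sets out from 10 and returns at 18. Copper hydride conjugate reduction of 10 (Cu(OAc)2, 1,2-bis(diphenylphosphino)benzene, polymethylhydrosiloxane, t-BuOH) would give the saturated ester F1 as a mixture at the methyl-bearing carbon, which is of no consequence. Aminolysis with pyrrolidine and AlMe3 would give the pyrrolidine amide F2. Tf2O and 2,4,6-collidine in 1,2-dichloroethane at reflux would convert it into the keteniminium triflate F3, which should add across the E-alkene to the cyclobutaniminium triflate F4, hydrolysed on aqueous work-up to the cyclobutanone F5. Wittig methylenation would give the methylidene compound F6, Bu4NF the diol F7 and Dess–Martin oxidation the keto aldehyde F8. Dehydrogenation of the ring ketone with IBX in DMSO can run only toward the methyl-bearing carbon, because the other α-carbon is a bridgehead, and would deliver 18.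

Step 16. The tertiary C10 radical may be reduced before it cyclises or may add at C8, and the strongly electrophilic sulfonyl enone may be consumed by the alcohol or the hydride before the radical forms. The fallback uses a reductive radical conjugate addition to a plain vinyl ketone followed by re-oxidation; it sets out from 18 and returns at 23. Vinylmagnesium bromide (THF, −78 °C) would give the allylic alcohol F9 and Dess–Martin oxidation the vinyl ketone F10. Under the Fe(acac)3/PhSiH3 conditions the C10 radical should add to the unsubstituted terminal carbon (7-endo, no regiochemical ambiguity), and reduction and protonation of the α-keto radical would give the saturated diketone F11. Dehydrogenation of the C7 ketone with IBX, possible only toward C8–C9 because C6 is quaternary, would give 23.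

Step 18. Facial selection rests entirely on the catalyst and may be weak if the quaternary C6 and the vinylic C8 are not differentiated well enough, and the hindered ketone may react slowly. The fallback gives up asymmetric induction in favour of separation and recycling; it sets out from 24 and returns at 26. Reduction of 24 with i-Bu2AlH (THF, −78 °C) would give 25 together with its C7-epimeric dienol ether alcohol F12. Methanolysis (K2CO3, MeOH) would give 26 and the C7-epimeric alcohol F13, which are diastereomers and should be separable by chromatography. F13 would be oxidised with MnO2 back to 23 and passed through steps 17 and 18 again.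

Further compounds
F1 | step 9 | methyl (5R,6E)-5,9-bis[(tert-butyldimethylsilyl)oxy]-3,8,8-trimethylnon-6-enoate (C3 epimers) | COC(=O)CC(C)C[C@@H](O[Si](C)(C)C(C)(C)C)/C=C/C(C)(C)CO[Si](C)(C)C(C)(C)C
F2 | step 9 | 1-{(5R,6E)-5,9-bis[(tert-butyldimethylsilyl)oxy]-3,8,8-trimethylnon-6-enoyl}pyrrolidine | O=C(CC(C)C[C@@H](O[Si](C)(C)C(C)(C)C)/C=C/C(C)(C)CO[Si](C)(C)C(C)(C)C)N1CCCC1
F3 | step 9 | keteniminium triflate derived from F2 | C(=C=[N+]1CCCC1)C(C)C[C@@H](O[Si](C)(C)C(C)(C)C)/C=C/C(C)(C)CO[Si](C)(C)C(C)(C)C.[O-]S(=O)(=O)C(F)(F)F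
F4 | step 9 | cyclobutaniminium triflate (pyrrolidinium analogue of F5) | CC(C)(C)[Si](C)(C)OCC(C)(C)[C@@H]2[C@H]3[C@H](O[Si](C)(C)C(C)(C)C)CC(C)[C@@H]2C3=[N+]1CCCC1.[O-]S(=O)(=O)C(F)(F)F
F5 | step 9 | 2-[(tert-butyldimethylsilyl)oxy]-7-{1-[(tert-butyldimethylsilyl)oxy]-2-methylpropan-2-yl}-4-methylbicyclo[3.1.1]heptan-6-one (core as in 14, C4 epimers) | CC(C)(C)[Si](C)(C)OCC(C)(C)[C@@H]2[C@H]3[C@H](O[Si](C)(C)C(C)(C)C)CC(C)[C@@H]2C3=O
F6 | step 9 | 6-methylidene analogue of F5 | CC(C)(C)[Si](C)(C)OCC(C)(C)[C@@H]2[C@H]3[C@H](O[Si](C)(C)C(C)(C)C)CC(C)[C@@H]2C3=C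
F7 | step 9 | 7-(1-hydroxy-2-methylpropan-2-yl)-4-methyl-6-methylidenebicyclo[3.1.1]heptan-2-ol (core as in 16) | OCC(C)(C)[C@@H]2[C@H]3[C@H](O)CC(C)[C@@H]2C3=C
F8 | step 9 | 2-methyl-2-(4-methyl-6-methylidene-2-oxobicyclo[3.1.1]heptan-7-yl)propanal (core as in 18, C4 epimers) | O=CC(C)(C)[C@@H]2[C@H]3C(=O)CC(C)[C@@H]2C3=C
F9 | step 16 | (1R,5R,7S)-7-(3-hydroxy-2-methylpent-4-en-2-yl)-4-methyl-6-methylidenebicyclo[3.1.1]hept-3-en-2-one (carbinol epimers) | C=CC(O)C(C)(C)[C@@H]2[C@H]3C(=O)C=C(C)[C@@H]2C3=C
F10 | step 16 | (1R,5R,7S)-4-methyl-6-methylidene-7-(2-methyl-3-oxopent-4-en-2-yl)bicyclo[3.1.1]hept-3-en-2-one | C=CC(=O)C(C)(C)[C@@H]2[C@H]3C(=O)C=C(C)[C@@H]2C3=C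
F11 | step 16 | (4R,5S,10R,11R)-longipin-2-ene-1,7-dione | O=C1C(C)(C)[C@@H]2[C@H]3C(=O)C=C(C)[C@@H]2[C@@]3(C)CC1
F12 | step 18 | C7 epimer of 25 | O[C@@H]1C(C)(C)[C@@H]2[C@H]3C(O[Si](C)(C)C)=CC(=C)[C@@H]2[C@@]3(C)C=C1
F13 | step 18 | (4R,5S,7S,10R,11R)-7-hydroxylongipina-2,8-dien-1-one (C7 epimer of 26) | O[C@@H]1C(C)(C)[C@@H]2[C@H]3C(=O)C=C(C)[C@@H]2[C@@]3(C)C=C1
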